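**Plan**

- Retrosynthesis: the benzylic aryl ether C4–O–C6' is cut first (Mitsunobu, inversion at C4). This reduces the target to two copies of one cis-(3R,4R)-4-oxygenated 6,8-dioxy-7-methoxy-3-methylisochromanone. In that monomer the lactone O2–C3 bond and the C4–O bond are cut together (alkene dioxygenation with ester participation), then the aryl–CO2Me bond and the propenyl C=C.
- Forward: 4-O-methylgallate ester → bis-allyl ether → ortho-bromide → benzaldehyde → (E)-propenyl arene → ortho-ester. The δ-lactone ring then closes on C3. The monomer is divided into a C4 alcohol and a 6,8-diphenol, which are joined and deprotected.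
- Enabling feature: the ester carbonyl on C8a stands ortho to the C4a-bound (E)-CH=CH–CH3 unit of an arene made electron-rich by the oxygens on C6, C7 and C8. With the styrene coplanar with the benzene ring, the carbonyl oxygen can reach C3 (six-membered, endo) but not the p-lobe of benzylic C4.
- Stereochemistry: a lactate-derived chiral aryl-λ3-iodane sets C3 and C4 of the monomer (3R,4R, cis) in one operation, so all four stereocentres of the target stem from that step. The Mitsunobu coupling inverts C4 of the upper half to S (trans).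

Key step: step 9

Assumption: the (S,S)-configured lactate iodane is assumed to attack the alkene face that leads to the (3R,4R) series; if the opposite sense is found, the mirror-image reagent from methyl (S)-lactate is used with no other change.

**Route**

Step 1
Reactants: 1 methyl 3,5-dihydroxy-4-methoxybenzoate
Product: 2 methyl 4-methoxy-3,5-bis(prop-2-en-1-yloxy)benzoate
Conditions: allyl bromide, K2CO3, DMF, 60 °C
Reagents that add atoms: allyl bromide, C=CCBr
Why: Williamson O-alkylation of both phenols; the methyl ester and the flanked 4-OMe are inert, and allyl is chosen because it can later be removed without acid or hydrogen.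

Step 2
Reactants: 2 methyl 4-methoxy-3,5-bis(prop-2-en-1-yloxy)benzoate
Product: 3 methyl 2-bromo-4-methoxy-3,5-bis(prop-2-en-1-yloxy)benzoate
Conditions: NBS (1.05 equiv), MeCN, 0 °C to rt
Reagents that add atoms: N-bromosuccinimide, O=C1CCC(=O)N1Br
Why: Electrophilic aromatic bromination at one of the two equivalent free positions, each ortho and para to an allyloxy group, as with 3,4,5-trialkoxybenzoates; the first bromine deactivates the ring against a second substitution.

Step 3
Reactants: 3 methyl 2-bromo-4-methoxy-3,5-bis(prop-2-en-1-yloxy)benzoate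
Product: 4 [2-bromo-4-methoxy-3,5-bis(prop-2-en-1-yloxy)phenyl]methanol
Conditions: i-Bu2AlH (2.5 equiv), CH2Cl2, −78 to 0 °C
Reagents that add atoms: none
Why: Hydride reduction of the ester to the primary benzylic alcohol; the aryl bromide and allyl ethers are untouched at low temperature.

Step 4
Reactants: 4 [2-bromo-4-methoxy-3,5-bis(prop-2-en-1-yloxy)phenyl]methanol
Product: 5 2-bromo-4-methoxy-3,5-bis(prop-2-en-1-yloxy)benzaldehyde
Conditions: MnO2, CH2Cl2, rt
Reagents that add atoms: none
Why: Chemoselective oxidation of a benzylic alcohol to the aldehyde with activated MnO2, without over-oxidation.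

Step 5
Reactants: 5 2-bromo-4-methoxy-3,5-bis(prop-2-en-1-yloxy)benzaldehyde
Product: 6 2-bromo-4-methoxy-1-[(E)-prop-1-en-1-yl]-3,5-bis(prop-2-en-1-yloxy)benzene
Conditions: 5-(ethylsulfonyl)-1-phenyl-1H-tetrazole, KN(SiMe3)2, DME, −60 °C to rt; aq. NH4Cl
Reagents that add atoms: 5-(ethylsulfonyl)-1-phenyl-1H-tetrazole, CCS(=O)(=O)c1nnnn1-c1ccccc1
Why: Julia–Kocienski olefination; phenyltetrazolyl sulfones with aromatic aldehydes under potassium amide in DME should give the (E)-alkene through anti addition, Smiles rearrangement and anti elimination.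

Step 6
Reactants: 6 2-bromo-4-methoxy-1-[(E)-prop-1-en-1-yl]-3,5-bis(prop-2-en-1-yloxy)benzene
Product: 8 methyl 3-methoxy-6-[(E)-prop-1-en-1-yl]-2,4-bis(prop-2-en-1-yloxy)benzoate, via aryllithium 7 (not isolated)
Conditions: n-BuLi, THF, −78 °C; then transferred into ClCO2Me, THF, −78 to 0 °C
Reagents that add atoms: methyl chloroformate, COC(=O)Cl
Why: Bromine–lithium exchange is faster at −78 °C than carbolithiation of the styrene or attack on the allyl ethers, and inverse addition to excess chloroformate gives the hindered benzoate without ketone formation.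

Step 7
Reactants: 9 2-iodobenzene-1,3-diol; 10 methyl (R)-lactate
Product: 11 dimethyl (2S,2'S)-2,2'-[(2-iodo-1,3-phenylene)bis(oxy)]dipropanoate
Conditions: 10 (2.2 equiv in all), PPh3 (2.4 equiv), DIAD (2.4 equiv), THF, 0 °C to rt
Reagents that add atoms: methyl (R)-lactate (second equivalent of 10), C[C@@H](O)C(=O)OC
Why: Double Mitsunobu etherification in which each of the two acidic phenols of 9 takes up one molecule of methyl (R)-lactate, so two equivalents of 10 are consumed; each lactate carbon reacts by SN2 with inversion (R to S).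

Step 8
Reactants: 11 dimethyl (2S,2'S)-2,2'-[(2-iodo-1,3-phenylene)bis(oxy)]dipropanoate
Product: 12 dimethyl (2S,2'S)-2,2'-{[2-(diacetoxy-λ3-iodanyl)-1,3-phenylene]bis(oxy)}dipropanoate
Conditions: NaBO3·4H2O, AcOH, 50 °C
Reagents that add atoms: acetic acid, CC(=O)O
Why: Standard perborate oxidation of an aryl iodide to the trivalent iodine diacetate in acetic acid; the lactate stereocentres are not involved.

Step 9
Reactants: 8 methyl 3-methoxy-6-[(E)-prop-1-en-1-yl]-2,4-bis(prop-2-en-1-yloxy)benzoate; 12 dimethyl (2S,2'S)-2,2'-{[2-(diacetoxy-λ3-iodanyl)-1,3-phenylene]bis(oxy)}dipropanoate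
Product: 14 (3R,4R)-7-methoxy-3-methyl-1-oxo-6,8-bis(prop-2-en-1-yloxy)-3,4-dihydro-1H-isochromen-4-yl acetate, via iodanyl dialkoxycarbenium ion 13 (not isolated)
Conditions: 12 (1.3 equiv), BF3·OEt2 (2 equiv), AcOH (10 equiv), CH2Cl2, −80 to −40 °C
Reagents that add atoms: acetic acid, CC(=O)O
Why: The BF3-activated trivalent iodine centre of 12 adds to one face of the electron-rich C3=C4 styrene bond while the ortho ester carbonyl oxygen attacks C3 from the opposite face, giving ion 13; acetate (from the medium, in exchange with the acetate ligands of 12) then displaces the aryliodanyl hypernucleofuge at benzylic C4 with inversion (releasing iodoarene 11) and a second acetate removes the O-methyl group as methyl acetate. The closest known reaction type is the enantioselective endo-selective oxylactonization of ortho-alk-1-enylbenzoates with lactate-derived aryl-λ3-iodanes (a Prévost–Woodward-type alkene dioxygenation with ester participation), which has been applied to polyalkoxylated benzoates. The δ-lactone ring closes in the 6-endo-trig mode by formation of the O2–C3 bond. C3 is set by the reagent-controlled choice of alkene face (the two (S)-lactate arms fold over the iodine centre), and C4 follows from it stereospecifically, since anti addition across the E alkene followed by one SN2 inversion gives the cis (3R,4R) pair. The step needs 6-endo rather than 5-exo closure, secured because conjugation keeps the alkene coplanar with the ring so that the carbonyl oxygen on C8a can reach C3 but not the p-lobe of benzylic C4, and it needs attack on the styrene rather than on the two O-allyl groups, secured by the far higher nucleophilicity of the trialkoxystyrene at −80 °C.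

Step 10
Reactants: 14 (3R,4R)-7-methoxy-3-methyl-1-oxo-6,8-bis(prop-2-en-1-yloxy)-3,4-dihydro-1H-isochromen-4-yl acetate
Product: 15 (3R,4R)-4-hydroxy-7-methoxy-3-methyl-6,8-bis(prop-2-en-1-yloxy)-3,4-dihydro-1H-isochromen-1-one
Conditions: K2CO3 (cat.), MeOH, 0 °C
Reagents that add atoms: none
Why: Base-catalysed transesterification (Zemplén type) removes the secondary acetate, while the lactone carbonyl, flanked by the C8 allyloxy group and the ring, is much less electrophilic; no stereocentre is touched.

Step 11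
Reactants: 14 (3R,4R)-7-methoxy-3-methyl-1-oxo-6,8-bis(prop-2-en-1-yloxy)-3,4-dihydro-1H-isochromen-4-yl acetate
Product: 16 (3R,4R)-6,8-dihydroxy-7-methoxy-3-methyl-1-oxo-3,4-dihydro-1H-isochromen-4-yl acetate
Conditions: Pd(PPh3)4 (cat.), morpholine, THF, rt
Reagents that add atoms: none
Why: Tsuji–Trost deallylation by zerovalent palladium with morpholine as the allyl acceptor; the secondary acetate and the lactone survive these near-neutral conditions.

Step 12
Reactants: 15 (3R,4R)-4-hydroxy-7-methoxy-3-methyl-6,8-bis(prop-2-en-1-yloxy)-3,4-dihydro-1H-isochromen-1-one; 16 (3R,4R)-6,8-dihydroxy-7-methoxy-3-methyl-1-oxo-3,4-dihydro-1H-isochromen-4-yl acetate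
Product: 17 (3R,4R)-8-hydroxy-7-methoxy-6-{[(3R,4S)-7-methoxy-3-methyl-1-oxo-6,8-bis(prop-2-en-1-yloxy)-3,4-dihydro-1H-isochromen-4-yl]oxy}-3-methyl-1-oxo-3,4-dihydro-1H-isochromen-4-yl acetate
Conditions: PPh3, DIAD, THF, 0 °C to rt
Reagents that add atoms: none
Why: Mitsunobu etherification in which the non-chelated 6-OH of 16 (para to the lactone carbonyl, the more acidic phenol) displaces the phosphonium-activated C4 hydroxyl of 15 by SN2 with inversion (R to S), giving the trans upper half; the hydrogen-bonded 8-OH should not compete.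

Step 13
Reactants: 17 (3R,4R)-8-hydroxy-7-methoxy-6-{[(3R,4S)-7-methoxy-3-methyl-1-oxo-6,8-bis(prop-2-en-1-yloxy)-3,4-dihydro-1H-isochromen-4-yl]oxy}-3-methyl-1-oxo-3,4-dihydro-1H-isochromen-4-yl acetate
Product: 18 (3R,4S)-4-{[(3R,4R)-4,8-dihydroxy-7-methoxy-3-methyl-1-oxo-3,4-dihydro-1H-isochromen-6-yl]oxy}-6,8-dihydroxy-7-methoxy-3-methyl-3,4-dihydro-1H-isochromen-1-one
Conditions: Pd(PPh3)4 (cat.), K2CO3, MeOH, rt; aq. NH4Cl
Reagents that add atoms: none
Why: One-pot Tsuji–Trost deallylation by zerovalent palladium with methoxide as allyl acceptor and Zemplén-type methanolysis of the C4' acetate; no acid or hydrogen is used, so the benzylic aryl ether and the benzylic alcohol should stay intact.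

**Compound list**

1 | methyl 3,5-dihydroxy-4-methoxybenzoate | COC(=O)c1cc(O)c(OC)c(O)c1 | starting material
2 | methyl 4-methoxy-3,5-bis(prop-2-en-1-yloxy)benzoate | COC(=O)c1cc(OCC=C)c(OC)c(OCC=C)c1 | intermediate
3 | methyl 2-bromo-4-methoxy-3,5-bis(prop-2-en-1-yloxy)benzoate | COC(=O)c1cc(OCC=C)c(OC)c(OCC=C)c1Br | intermediate
4 | [2-bromo-4-methoxy-3,5-bis(prop-2-en-1-yloxy)phenyl]methanol | OCc1cc(OCC=C)c(OC)c(OCC=C)c1Br | intermediate
5 | 2-bromo-4-methoxy-3,5-bis(prop-2-en-1-yloxy)benzaldehyde | O=Cc1cc(OCC=C)c(OC)c(OCC=C)c1Br | intermediate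
6 | 2-bromo-4-methoxy-1-[(E)-prop-1-en-1-yl]-3,5-bis(prop-2-en-1-yloxy)benzene | C/C=C/c1cc(OCC=C)c(OC)c(OCC=C)c1Br | intermediate
7 | {3-methoxy-6-[(E)-prop-1-en-1-yl]-2,4-bis(prop-2-en-1-yloxy)phenyl}lithium (not isolated) | [Li]c1c(/C=C/C)cc(OCC=C)c(OC)c1OCC=C | intermediate
8 | methyl 3-methoxy-6-[(E)-prop-1-en-1-yl]-2,4-bis(prop-2-en-1-yloxy)benzoate | COC(=O)c1c(/C=C/C)cc(OCC=C)c(OC)c1OCC=C | intermediate
9 | 2-iodobenzene-1,3-diol | Oc1cccc(O)c1I | starting material
10 | methyl (2R)-2-hydroxypropanoate (methyl (R)-lactate) | C[C@@H](O)C(=O)OC | starting material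
11 | dimethyl (2S,2'S)-2,2'-[(2-iodo-1,3-phenylene)bis(oxy)]dipropanoate | COC(=O)[C@H](C)Oc1cccc(O[C@@H](C)C(=O)OC)c1I | intermediate
12 | dimethyl (2S,2'S)-2,2'-{[2-(diacetoxy-λ3-iodanyl)-1,3-phenylene]bis(oxy)}dipropanoate | CC(=O)OI(OC(C)=O)c1c(O[C@@H](C)C(=O)OC)cccc1O[C@@H](C)C(=O)OC | intermediate
13 | (3R,4S)-4-{acetoxy[2,6-bis({[(2S)-1-methoxy-1-oxopropan-2-yl]oxy})phenyl]-λ3-iodanyl}-1,7-dimethoxy-3-methyl-6,8-bis(prop-2-en-1-yloxy)-3,4-dihydroisochromenylium acetoxy(trifluoro)borate (not isolated) | C=CCOc1cc2c(c(OCC=C)c1OC)C(OC)=[O+][C@H](C)[C@H]2I(OC(C)=O)c1c(O[C@@H](C)C(=O)OC)cccc1O[C@@H](C)C(=O)OC.CC(=O)O[B-](F)(F)F | intermediate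
14 | (3R,4R)-7-methoxy-3-methyl-1-oxo-6,8-bis(prop-2-en-1-yloxy)-3,4-dihydro-1H-isochromen-4-yl acetate | C=CCOc1cc2c(c(OCC=C)c1OC)C(=O)O[C@H](C)[C@@H]2OC(C)=O | intermediate
15 | (3R,4R)-4-hydroxy-7-methoxy-3-methyl-6,8-bis(prop-2-en-1-yloxy)-3,4-dihydro-1H-isochromen-1-one | C=CCOc1cc2c(c(OCC=C)c1OC)C(=O)O[C@H](C)[C@@H]2O | intermediate
16 | (3R,4R)-6,8-dihydroxy-7-methoxy-3-methyl-1-oxo-3,4-dihydro-1H-isochromen-4-yl acetate | Oc1cc2c(c(O)c1OC)C(=O)O[C@H](C)[C@@H]2OC(C)=O | intermediate
17 | (3R,4R)-8-hydroxy-7-methoxy-6-{[(3R,4S)-7-methoxy-3-methyl-1-oxo-6,8-bis(prop-2-en-1-yloxy)-3,4-dihydro-1H-isochromen-4-yl]oxy}-3-methyl-1-oxo-3,4-dihydro-1H-isochromen-4-yl acetate | COc1c(OCC=C)cc2c(c1OCC=C)C(=O)O[C@H](C)[C@H]2Oc1cc2c(c(O)c1OC)C(=O)O[C@H](C)[C@@H]2OC(C)=O | intermediate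
18 | (3R,4S)-4-{[(3R,4R)-4,8-dihydroxy-7-methoxy-3-methyl-1-oxo-3,4-dihydro-1H-isochromen-6-yl]oxy}-6,8-dihydroxy-7-methoxy-3-methyl-3,4-dihydro-1H-isochromen-1-one | COc1c(O)cc2c(c1O)C(=O)O[C@H](C)[C@H]2Oc1cc2c(c(O)c1OC)C(=O)O[C@H](C)[C@@H]2O | target

**Step count and risks**

Total step count: 13 (including the two steps that make reagent 12).
Longest linear sequence: 10 steps (steps 1–6, 9, 10, 12, 13).

Steps most likely to fail:

1. Step 9. What may go wrong: insufficient enantiofacial discrimination by the iodane on this very electron-rich, fully substituted styrene, or partial ionisation of the C4–iodine bond with erosion of the syn course. Fallback, setting out from 8 and coming back at 15: stereocontrol is moved from the lactonization to a ketone reduction. The oxidative lactonization is run without chiral information (PhI(OAc)2, BF3·OEt2, AcOH, CH2Cl2, −78 °C) to give the racemic cis/trans 4-acetoxy lactone F1. K2CO3 in MeOH gives the racemic 4-hydroxy lactone F2. Dess–Martin periodinane gives the stereolabile 7-methoxy-3-methyl-6,8-bis(allyloxy)isochroman-1,4-dione F3. Noyori-type asymmetric transfer hydrogenation under dynamic kinetic resolution (RuCl(p-cymene)[(S,S)-TsDPEN], HCO2H/Et3N) should reduce the C4 ketone from the face opposite the C3 methyl while C3 epimerises through the enol, giving cis-(3R,4R)-15. Acetylation of part of 15 (Ac2O, pyridine) supplies 14 for step 11.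

2. Step 12. What may go wrong: E2 loss of the activated C4 oxygen to give the 3-methylisocoumarin, or ionisation at C4 with loss of stereochemical fidelity and C-alkylation of the phenol. Fallback, setting out from 8 and 16 and coming back at 17: the ether is made by epoxide opening instead of alcohol activation. Shi epoxidation of 8 (D-fructose-derived ketone, Oxone (2KHSO5·KHSO4·K2SO4), K2CO3, MeCN/dimethoxymethane/buffer, 0 °C) gives methyl 3-methoxy-6-[(2R,3R)-3-methyloxiran-2-yl]-2,4-bis(allyloxy)benzoate F4. The 6-phenoxide of 16 (Cs2CO3, DMF, 60 °C) should open F4 at the benzylic carbon with inversion, and the C3 alkoxide so released closes onto the ortho ester in the same flask. The ether bond, the trans relationship and the upper lactone then arise together to give 17.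

3. Step 13. What may go wrong: once the C4' acetate is gone, base-induced acyl transfer (ring contraction of the cis-4-hydroxy lactone to a phthalide) or lactone methanolysis, and E2 loss of the aryloxide from the upper ring. Fallback, setting out from 15 and coming back at 18: the lower half carries a silyl ether instead of the acetate, so that no alkoxide base is needed at the end. Alcohol 15 is silylated (TBSOTf, 2,6-lutidine, CH2Cl2) to the 4-O-TBS ether F5 and deallylated (Pd(PPh3)4, morpholine, THF) to the silylated diphenol F6. F6 is coupled with 15 under the conditions of step 12 to the silyl-protected bis-allyl dimer F7. F7 is deallylated (Pd(PPh3)4, morpholine, THF) to the silylated tetraphenol F8, which is desilylated with HF·pyridine in THF to give 18.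

**Further compounds**

F1 | step 9 | rac-7-methoxy-3-methyl-1-oxo-6,8-bis(prop-2-en-1-yloxy)-3,4-dihydro-1H-isochromen-4-yl acetate (cis/trans mixture) | C=CCOc1cc2c(c(OCC=C)c1OC)C(=O)OC(C)C2OC(C)=O
F2 | step 9 | rac-4-hydroxy-7-methoxy-3-methyl-6,8-bis(prop-2-en-1-yloxy)-3,4-dihydro-1H-isochromen-1-one (cis/trans mixture) | C=CCOc1cc2c(c(OCC=C)c1OC)C(=O)OC(C)C2O
F3 | step 9 | rac-7-methoxy-3-methyl-6,8-bis(prop-2-en-1-yloxy)-1H-isochromene-1,4(3H)-dione | C=CCOc1cc2c(c(OCC=C)c1OC)C(=O)OC(C)C2=O
F4 | step 12 | methyl 3-methoxy-6-[(2R,3R)-3-methyloxiran-2-yl]-2,4-bis(prop-2-en-1-yloxy)benzoate | C[C@H]1O[C@@H]1c1cc(OCC=C)c(OC)c(OCC=C)c1C(=O)OC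
F5 | step 13 | (3R,4R)-4-[(tert-butyldimethylsilyl)oxy]-7-methoxy-3-methyl-6,8-bis(prop-2-en-1-yloxy)-3,4-dihydro-1H-isochromen-1-one | C=CCOc1cc2c(c(OCC=C)c1OC)C(=O)O[C@H](C)[C@@H]2O[Si](C)(C)C(C)(C)C
F6 | step 13 | (3R,4R)-4-[(tert-butyldimethylsilyl)oxy]-6,8-dihydroxy-7-methoxy-3-methyl-3,4-dihydro-1H-isochromen-1-one | Oc1cc2c(c(O)c1OC)C(=O)O[C@H](C)[C@@H]2O[Si](C)(C)C(C)(C)C
F7 | step 13 | (3R,4S)-4-({(3R,4R)-4-[(tert-butyldimethylsilyl)oxy]-8-hydroxy-7-methoxy-3-methyl-1-oxo-3,4-dihydro-1H-isochromen-6-yl}oxy)-7-methoxy-3-methyl-6,8-bis(prop-2-en-1-yloxy)-3,4-dihydro-1H-isochromen-1-one | COc1c(OCC=C)cc2c(c1OCC=C)C(=O)O[C@H](C)[C@H]2Oc1cc2c(c(O)c1OC)C(=O)O[C@H](C)[C@@H]2O[Si](C)(C)C(C)(C)C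
F8 | step 13 | (3R,4S)-4-({(3R,4R)-4-[(tert-butyldimethylsilyl)oxy]-8-hydroxy-7-methoxy-3-methyl-1-oxo-3,4-dihydro-1H-isochromen-6-yl}oxy)-6,8-dihydroxy-7-methoxy-3-methyl-3,4-dihydro-1H-isochromen-1-one | COc1c(O)cc2c(c1O)C(=O)O[C@H](C)[C@H]2Oc1cc2c(c(O)c1OC)C(=O)O[C@H](C)[C@@H]2O[Si](C)(C)C(C)(C)C
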